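All runs are simulated with constants of no real substance; noise was put on by code.

**Time of reading.** West was read after 3.0 d and south-east after 0.80 d, from the same charge of 20 mM of each substrate under held gas, so I looked for a time of the flask to set these two against.

| setting | Sunday's | west | south-east |
|---|---|---|---|
| left-handed substrate | 10 mM | 20 mM | 20 mM |
| right-handed substrate | 10 mM | 20 mM | 20 mM |
| gas | 7.1 mM (held) | 7.1 mM (held) | 7.1 mM (held) |
| remark | run made earlier |  |  |
| time |  | 3.0 d | 0.80 d |

- Sunday's (time / h: left-handed product / %, right-handed product / %): 0.833: 1.0, 0.2; 2.00: 3.4, 0.1; 4.00: 9.2, 1.8; 6.00: 15.3, 2.9; 8.00: 20.4, 4.3; 12.0: 29.3, 9.2; 15.0: 35.3, 12.6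

(readings scatter by 0.3 percentage points)

- partner is single-handed; left-handed substrate and right-handed substrate are mirror images of each other, charged as a racemate, each of them at the stated concentration
- at the start none of the gas is in solution
- an excess is the difference of the two amounts in percent of their sum
- an excess is below zero if the other one leads
- the handed part of partner does not stay in what it makes, so the products of the two hands are mirror images too

* which one finishes higher in excess of left-handed product over right-handed product in the product ("neither" within 2 percentage points) (west / south-east / neither)
* excess of left-handed product over right-handed product in the product at the end, west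
* excess of left-handed product over right-handed product in the product at the end, south-east

**Excess half-life.** In Sunday's run the excess of left-handed product read 65.2 % at 8.00 h, where right-handed product stood at 4.3 % against a scatter of 0.3 percentage points, and 47.4 % at 15.0 h. The products being mirror images, I took zero as where this excess was heading, and from these two readings I reckoned its excess half-life, an apparent first-order half-life, as 15.2 h. Sunday's charge was 10 mM, so carrying this half-life to 20 mM was my assumption, not a reading.

**Two times.** West's time of reading came to 4.73 of these half-lives and south-east's to 1.26. Counting on from the last reading of Sunday's run, I expected 3.54 % for west and 39.1 % for south-east, a gap of 36 points against a margin of 2 points.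

**The forecast.** The forecast gave 33 % for south-east, lower than my figure, and, reasoning for west that “the excess must approach zero”, 3 % for that flask, and it named south-east.

**The result.** West gave 2.85 % and south-east 38.0 %, so south-east finished higher; Sunday's run with its own charge, taken to the 0.80 d of south-east, came to 36.9 %.

    partner + left-handed substrate → left-handed product (k = 33.0 /M/h)
    partner + right-handed substrate → right-handed product (k = 1.10 /M/h)
    left-handed substrate ⇌ right-handed substrate (k = 1.10 /h)
    gas ⇌ partner, rate k4*(csat - [partner]) (kL = 0.210 /h)
    left-handed product ⇌ right-handed product (k = 0.0570 /h)
    2 partner → self-condensation product (k = 6.30 /M/h)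

**Further reading.** Counted on from Sunday's reading at 15.0 h with the half-life of 15.2 h, a reading of west at 20 h came out at 37.7 %, and that flask stood at 36.7 %.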